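## The problem

Germacrane numbering is used throughout: C1 ketone, C2 and C3 methylenes, C4–C5 epoxide (C15 methyl on C4), C6 lactone CH–O, C7=C11 butenolide alkene, C8 tiglate carbon, C9 methylene, C10 acetoxy carbon (C14 methyl), C12 lactone carbonyl, C13 acetoxymethyl.

- The skeleton is a ten-membered carbocycle (C1–C10) fused through C6–C7 to a butenolide. Its tetrasubstituted C7=C11 bond carries four different oxygenated carbons: C6 and C8 on C7, C12 (cis to C6) and C13 (cis to C8) on C11. Any open-chain precursor of the lactone therefore has an alkene geometry to control.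
- Of the five stereocenters, C10 is quaternary and isolated and is best bought. C6 and C8 are allylic carbinol carbons on either side of the sp2 carbon C7; neither can be relayed reliably from C10 or from the other, so each needs its own reagent control. C4 and C5 can be set last from an (E)-C4=C5 alkene, where the lactone junction at C6 fixes the ring conformation and the exposed face.
- Several groups will not survive rough treatment: the tertiary α-acetoxy ketone (acetyl shift to a free C8 hydroxyl under base), the acid-sensitive epoxide, and H6, which is allylic and γ to the lactone carbonyl. Zerovalent palladium ionizes the allylic C13 acetate, the allylic C8 tiglate and, as long as C4=C5 exists, the vinyl-lactone C6–O bond.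
- A free C8 hydroxyl lies 1,4 to C1 and closes a γ-lactone onto any activated C1 carboxyl derivative.
- Direct closure of the ten-membered ring fights entropy and transannular strain.
- The enabling feature: the C1 ketone can enolize only toward C2 because C10 is quaternary, and C2 is bonded to C3, which is allylic to C4=C5. C2–C3 is the only CH2–CH2 bond of the ring. A CO2 unit placed between C2 and C3 turns the ring into a twelve-membered allyl β-keto lactone, and loss of that CO2 under palladium catalysis re-forms C2–C3.

## Retrosynthesis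

**32 ⇒ 31 (C4–O and C5–O).** The epoxide is removed first. A vinyl epoxide would not survive the palladium step, and C4=C5 is the allyl unit of that step. The forward reaction must pick C4=C5 out of three alkenes (the other two are electron-poor) and the outer face of the ring.

**31 ⇒ 30 ⇒ 29 (acyl C–O bonds at C8 and C13).** Both esters are allylic and must come after the palladium step. Diol 29 differs in its hydroxyls (primary C13, hindered secondary C8), so acetate is placed first and tiglate second.

**29 ⇒ 27 (lactone C12–O bond and three Si–O bonds).** With C4=C5 in place the closed butenolide is a vinyl lactone that zerovalent palladium would open. It is therefore carried as the acyclic methyl ester with C6–O silylated. Fluoride must unmask C6–OH, which then closes onto the cis ester; this requires the ester of 27 to be cis to C6.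

**27 ⇒ 26 (C2–C3, the key cut).** Inserting CO2 into this bond gives the twelve-membered allyl β-keto lactone 26. Neighbouring cuts (C7–C8, C1–C2, C4=C5) would ask for a direct ten-membered closure at a hindered or stereogenic carbon. This cut creates no stereocenter, joins an unhindered primary allyl terminus to an enolate of fixed position, and replaces the medium-ring closure by an easy macrolactonization.

**26 ⇒ 24 ⇒ 23 ⇒ 20 + 21 (lactone O–C bond, then C1–C2).** The β-keto lactone is the capture product of an acylketene by the C3 hydroxyl. The acylketene comes from acyl Meldrum's acid 23, made from acid 20 and Meldrum's acid 21. No base or coupling reagent touches the seco-alcohol 24.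

**20 ⇒ 18 ⇒ 17 (acetate C–O; dioxolanone C–O bonds).** The C10 acetate and the free C1 acid are unveiled late from a dioxolanone, which protects both functions of the citramalate unit through the fragment union.

**17 ⇒ 15 ⇒ 11 + 14 (C8–H, then C7–C8).** The C8 carbinol is traced to ketone 15 so that its configuration is set by a CBS reagent and not by a remote center. The ketone comes from acylation of alkenylstannane 11 by acid chloride 14, which joins the two halves at the ketone oxidation level.

**14 ⇒ 13 ⇒ 12.** (R)-Citramalic acid 12 supplies C1, C8, C9, C10 and C14 with the C10 configuration in place. Acetonide formation differentiates its two carboxyls in one step.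

**11 ⇒ 9 (C7–Sn and C11–C13).** The tetrasubstituted alkene is made by syn addition of a stannyl group and a CH2OSi group across ynoate 9. Syn addition puts the ester cis to C6 and C13 cis to the tin that becomes C8, which is exactly the geometry the lactonization needs. The forward step must alkylate the alkenylcopper 10 before it equilibrates.

**9 ⇒ 8 ⇒ 6 + 7 (C6–C7).** Asymmetric addition of methyl propiolate 7 to enal 6 sets C6 by reagent control. It brings in C7, C11 and C12 and leaves C4=C5 already in place, so no epimerizable α-silyloxy aldehyde at C6 is ever needed.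

**6 ⇒ 5 ⇒ 4 ⇒ 3 ⇒ 1 + 2 (C4=C5).** A stabilized Wittig reaction of ylide 2 with glyoxal monoacetal 1 gives the (E)-trisubstituted alkene. The ester becomes C3–OH (PMB ether) and the acetal becomes the C6 aldehyde.

## Roads not taken

**Alternative 1: oxidative C6–H lactonization.** The cut is the lactone C6–O bond, traced back to a C6 methylene in the ten-membered dienoic acid A2. In the forward step Pd(OAc)2 with 1,2-bis(phenylsulfinyl)ethane and benzoquinone cleaves a doubly allylic C6–H bond and the C12 carboxylate closes onto C6 to give A1, which is identical with 31.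
- Merits: no oxygen is carried at C6, so one asymmetric step and one protecting group are saved; the step is biomimetic and late.
- Weak points: this C–H lactonization is established for terminal alkenes, not for an internal methylene in a medium ring. The allyl unit can form toward C4 or toward C11. C3–H, C15–H and C8–H compete. The catalytic cycle passes through zerovalent palladium in the presence of the C13 acetate and C8 tiglate. The C6 configuration would rest on ring conformation alone. A2 still needs the ten-membered ring and the geometrically defined alkylidene acid.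
- Comparison: this road is better at the end (the lactone is closed with both esters already in place) and in stereocenter count. The adopted plan sets against it a reagent-controlled C6 and a palladium step on a substrate with a single ionizable group.

**Alternative 2: Birch reduction and central alkene ozonolysis.** The cut is the C1/C6 pair of carbonyls, traced to the shared tetrasubstituted alkene of the bicyclic ketal A4. Ozone cleaves that alkene to give the ten-membered 1,6-diketone A3.
- Merits: the ring costs no cyclization entropy, the starting materials are cheap, and oxygen sits at C1 and C6 at once.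
- Weak points: A3 is far from the target. Its alkene is C3=C4 and (Z), and must become (E)-C4=C5. C10 is a tertiary C–H that needs stereocontrolled hydroxylation. C6 and C8 need stereoselective reductions. C7 needs the whole C11–C13 unit. 1,6-Cyclodecanediones collapse by transannular aldol reaction. Ozone must distinguish two alkenes.
- Comparison: for making the ring this road is better than the adopted plan, which spends sixteen steps before its ring closes. After A3 it would need at least as many steps again, with several regio- and stereochemical corrections of low predictability; the adopted plan builds every stereocenter before or independently of ring closure.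

**Alternative 3: Nozaki–Hiyama–Kishi closure.** The cut is C7–C8. Cathodically regenerated CrCl2 with NiCl2 turns the C7 bromide of bromobutenolide aldehyde A6 into an alkenylchromium species that adds to the C8 aldehyde, giving the 8-hydroxy macrocycle A5; tigloylation finishes.
- Merits: the butenolide geometry is locked in a ring from the start, so the acyclic alkene problem that step 7 exists to solve never arises. All other groups are final, and the ring closure is one step from the target. In these respects it is better.
- Weak points: the bond forms at a fully substituted alkenyl carbon in a direct ten-membered closure. The C8 configuration is left to the macrocyclic transition state. Low-valent nickel sits next to the C13 allylic acetate. The epoxide and both esters must be carried through a long linear synthesis of A6.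
- Comparison: the adopted plan pays four finishing steps and an acyclic geometry problem. In return it closes the ring between an unhindered primary carbon and a positionally fixed enolate without creating a stereocenter, and it sets C8 by a reagent.

Key step: step 17

Assumption: the target is the (4R,5R,6S,8S,10R) isomer read from the SMILES; in every precursor that still has C4=C5 the same spatial arrangement at C6 is named 6R because C7 then outranks C5, and iPr3SiOCH2Cl, Me6Sn2, tigloyl chloride and both ProPhenol enantiomers are treated as commercial.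

## Steps

Step 1
Reactants: 1 2,2-dimethoxyacetaldehyde (60% aqueous solution); 2 ethyl 2-(triphenylphosphoranylidene)propanoate
Product: 3 ethyl (2E)-4,4-dimethoxy-2-methylbut-2-enoate
Conditions: CH2Cl2, 25 °C
Reagents that add atoms: none
Why: Wittig olefination with a stabilized α-methyl ylide, which gives the (E)-2-methyl enoate with high selectivity and tolerates water; the acetal keeps the future C6 at the aldehyde level.

Step 2
Reactants: 3 ethyl (2E)-4,4-dimethoxy-2-methylbut-2-enoate
Product: 4 (2E)-4,4-dimethoxy-2-methylbut-2-en-1-ol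
Conditions: iBu2AlH (2.2 equiv), CH2Cl2, −78 °C; aqueous work-up
Reagents that add atoms: none
Why: 1,2-reduction of an enoate to the allylic alcohol (the future C3–OH) with iBu2AlH; the acetal is inert.

Step 3
Reactants: 4 (2E)-4,4-dimethoxy-2-methylbut-2-en-1-ol
Product: 5 1-({[(2E)-4,4-dimethoxy-2-methylbut-2-en-1-yl]oxy}methyl)-4-methoxybenzene
Conditions: NaH, 4-MeOC6H4CH2Cl, Bu4NI (cat.), THF/DMF, 0 → 25 °C
Reagents that add atoms: 4-methoxybenzyl chloride, COc1ccc(CCl)cc1
Why: Williamson etherification; PMB is chosen for C3–O because it is the one group later removed oxidatively in the presence of four silyl ethers.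

Step 4
Reactants: 5 PMB ether acetal
Product: 6 (2E)-4-[(4-methoxybenzyl)oxy]-3-methylbut-2-enal
Conditions: oxalic acid (aq.), THF, 25 °C
Reagents that add atoms: water, O
Why: Acid-catalysed acetal hydrolysis; mild acid spares the PMB ether and limits E/Z equilibration of the enal.

Step 5
Reactants: 6 (2E)-4-[(4-methoxybenzyl)oxy]-3-methylbut-2-enal; 7 methyl propiolate
Product: 8 methyl (4R,5E)-4-hydroxy-7-[(4-methoxybenzyl)oxy]-6-methylhept-5-en-2-ynoate
Conditions: (S,S)-ProPhenol (20 mol %), Me2Zn (3 equiv), toluene, 4 °C; aq. NH4Cl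
Reagents that add atoms: none
Why: ProPhenol/Me2Zn-catalysed asymmetric alkynylation of an enal with methyl propiolate (Trost), which forms C6–C7 and sets C6 by reagent control. The ligand enantiomer is the one that gives the 6R carbinol, taken as (S,S) on the usual model for enals; the (R,R) ligand is used if the sense proves opposite.

Step 6
Reactants: 8 methyl (4R,5E)-4-hydroxy-7-[(4-methoxybenzyl)oxy]-6-methylhept-5-en-2-ynoate
Product: 9 methyl (4R,5E)-4-[(tert-butyldimethylsilyl)oxy]-7-[(4-methoxybenzyl)oxy]-6-methylhept-5-en-2-ynoate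
Conditions: TBSOTf, 2,6-lutidine, CH2Cl2, −78 °C
Reagents that add atoms: tert-butyldimethylsilyl trifluoromethanesulfonate, CC(C)(C)[Si](C)(C)OS(=O)(=O)C(F)(F)F
Why: Silylation with a silyl triflate and a hindered base at low temperature avoids base-mediated isomerization of the γ-hydroxy ynoate to the 4-oxo enoate.

Step 7
Reactants: 9 silyloxy ynoate
Product: 11 methyl (2E,4R,5E)-4-[(tert-butyldimethylsilyl)oxy]-7-[(4-methoxybenzyl)oxy]-6-methyl-2-{[(triisopropylsilyl)oxy]methyl}-3-(trimethylstannyl)hepta-2,5-dienoate, via alkenylcopper 10 (not isolated)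
Conditions: Me3SnCu·SMe2 (from Me6Sn2, MeLi, CuBr·SMe2), THF, −78 °C; then iPr3SiOCH2Cl, −78 °C
Reagents that add atoms: hexamethylditin, C[Sn](C)(C)[Sn](C)(C)C; (triisopropylsiloxy)methyl chloride, CC(C)[Si](OCCl)(C(C)C)C(C)C
Why: Syn stannylcupration of a 2-alkynoate (Piers type) gives the α-cuprio β-stannyl ester 10, which is C-alkylated with retention by the reactive α-chloro ether, as in the known alkylations of such adducts. Syn addition places tin (the future C8) cis to the new CH2OTIPS (C13) and the ester cis to C6; no strongly coordinating co-solvent is added because it favours equilibration through the allenoate.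

Step 8
Reactants: 12 (R)-citramalic acid
Product: 13 2-[(4R)-2,2,4-trimethyl-5-oxo-1,3-dioxolan-4-yl]acetic acid
Conditions: Me2C(OMe)2, PPTS (cat.), CH2Cl2, 25 °C
Reagents that add atoms: 2,2-dimethoxypropane, COC(C)(C)OC
Why: Acetonide formation of an α-hydroxy acid; the five-membered dioxolanone forms selectively, masks C1 and the C10 hydroxyl together and leaves the C8 carboxyl free.

Step 9
Reactants: 13 dioxolanone acid
Product: 14 2-[(4R)-2,2,4-trimethyl-5-oxo-1,3-dioxolan-4-yl]acetyl chloride
Conditions: (COCl)2, DMF (cat.), CH2Cl2, 0 → 25 °C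
Reagents that add atoms: oxalyl chloride, O=C(Cl)C(Cl)=O
Why: Acid chloride formation under Vilsmeier catalysis; the dioxolanone is stable to these conditions.

Step 10
Reactants: 11 alkenylstannane; 14 acid chloride
Product: 15 methyl (2E,4R,5E)-4-[(tert-butyldimethylsilyl)oxy]-7-[(4-methoxybenzyl)oxy]-6-methyl-2-{[(triisopropylsilyl)oxy]methyl}-3-{2-[(4R)-2,2,4-trimethyl-5-oxo-1,3-dioxolan-4-yl]acetyl}hepta-2,5-dienoate
Conditions: Pd2(dba)3 (5 mol %), P(2-furyl)3 (20 mol %), THF, 50 °C
Reagents that add atoms: none
Why: Stille acylation of an alkenylstannane with an acid chloride, stereoretentive at C7, forms C7–C8 at the ketone level. The trimethylstannyl group and the furylphosphine are chosen to speed transmetalation at the fully substituted carbon; the new ketone is trans to the ester and cannot reach it.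

Step 11
Reactants: 15 enone
Product: 17 methyl (2Z,4R,5E)-4-[(tert-butyldimethylsilyl)oxy]-3-{(1S)-1-[(tert-butyldimethylsilyl)oxy]-2-[(4R)-2,2,4-trimethyl-5-oxo-1,3-dioxolan-4-yl]ethyl}-7-[(4-methoxybenzyl)oxy]-6-methyl-2-{[(triisopropylsilyl)oxy]methyl}hepta-2,5-dienoate, via C8 alcohol 16 (not isolated)
Conditions: (R)-Me-CBS (0.5 equiv), catecholborane, toluene, −78 °C; MeOH quench, evaporation; TBSOTf, 2,6-lutidine, CH2Cl2, −78 → 0 °C
Reagents that add atoms: tert-butyldimethylsilyl trifluoromethanesulfonate, CC(C)(C)[Si](C)(C)OS(=O)(=O)C(F)(F)F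
Why: Corey–Bakshi–Shibata reduction with the fully substituted alkenyl group as the large substituent; by the acetophenone model the (R)-catalyst should give 8S. Alcohol 16 is silylated without purification because a free C8–OH can translactonize onto the activated dioxolanone carbonyl (C1).

Step 12
Reactants: 17 bis-TBS dioxolanone
Product: 18 seco hydroxy acid (C1 carboxylic acid, C10 tertiary alcohol; otherwise as 17)
Conditions: LiOH, THF/H2O, 0 °C; then 1 M HCl to pH 3
Reagents that add atoms: water, O (delivered as hydroxide from LiOH)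
Why: Saponification of the dioxolanone, an activated acylal-type ester, is much faster than that of the hindered tetrasubstituted methyl enoate; acetone is lost and the C1 acid and C10 hydroxyl are unveiled.

Step 13
Reactants: 18 seco hydroxy acid
Product: 20 seco acetoxy acid (C10 acetate, C1 carboxylic acid), via mixed anhydride 19 (not isolated)
Conditions: Ac2O, pyridine, DMAP (cat.), 40 °C; then H2O/THF, 25 °C
Reagents that add atoms: acetic anhydride, CC(=O)OC(C)=O
Why: DMAP-catalysed acetylation; tertiary α-hydroxy acids acetylate readily because the carboxyl is first converted to the mixed anhydride and the neighbouring hydroxyl is then acylated, and water cleaves the residual anhydride 19 at the unhindered acetyl carbonyl.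

Step 14
Reactants: 20 seco acetoxy acid; 21 Meldrum's acid
Product: 23 acyl Meldrum's acid (enol form; C1 attached to C5 of the dioxanedione), via acid chloride 22 (not isolated)
Conditions: Me2C=C(Cl)NMe2, CH2Cl2, 0 °C; then Meldrum's acid, pyridine, 0 → 25 °C
Reagents that add atoms: none
Why: C-acylation of Meldrum's acid by an acid chloride (Oikawa–Yonemitsu), forming C1–C2; Ghosez's chloroenamine makes the hindered α-acetoxy acid chloride under neutral conditions that spare the silyl and PMB ethers.

Step 15
Reactants: 23 acyl Meldrum's acid (C3 PMB ether)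
Product: 24 seco alcohol (free C3–OH, acyl Meldrum's acid at C1)
Conditions: DDQ, CH2Cl2/pH 7 buffer, 0 °C
Reagents that add atoms: none
Why: Oxidative PMB cleavage; silyl ethers, the enoate and the acyl Meldrum's enol are inert to buffered DDQ, and the alcohol is freed only just before cyclization.

Step 16
Reactants: 24 seco alcohol
Product: 26 twelve-membered allyl β-keto lactone ((E)-C4=C5; 6R and 8S TBS ethers; 10R acetate; exocyclic C7=C11 with CO2Me cis to C6 and CH2OTIPS cis to C8), via acylketene 25 (not isolated)
Conditions: toluene (1 mM, slow addition), 100 °C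
Reagents that add atoms: none
Why: Thermolysis of the acyl Meldrum's acid releases acetone and CO2 to give acylketene 25, which the primary allylic alcohol captures intramolecularly (Boeckman-type acylketene macrolactonization). No base or activating reagent is present, and a twelve-membered ring with one (E)-alkene is unstrained.

Step 17
Reactants: 26 twelve-membered allyl β-keto lactone
Product: 27 ten-membered 1-keto (E)-4-ene (6R and 8S TBS ethers, 10R acetate, C12 methyl ester, C13 TIPS ether)
Conditions: Pd(PPh3)4 (10 mol %), THF (2 mM), 25 → 45 °C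
Reagents that add atoms: none
Why: Decarboxylative allylation of an allyl β-keto ester (Tsuji–Saegusa type, the palladium counterpart of the Carroll rearrangement), run on a lactone so that loss of CO2 contracts the ring by two atoms. Zerovalent palladium complexes C4=C5 and ionizes the primary allylic C3–O bond with inversion; the β-keto carboxylate loses CO2, and the enolate, which can only be the C1–C2 enolate because C10 is quaternary, recombines with the allyl unit inside the ion pair. The ten-membered ring closes when C2 attacks the C3 terminus with the allyl unit staying inside the ring; attack at C5 would be an 8-exo closure to a 2-alkenyl cyclooctanone and is disfavoured because C5 is secondary and flanked by the silyloxy-bearing C6. No stereocenter is formed. The (E) geometry should be retained because the (E)-allyl ester gives the syn allyl complex and C–C bond formation in the tight ion pair is faster than syn–anti exchange. Ionization is chemoselective because the oxygens at C6, C8 and C13 are silyl ethers, C12 is an acyclic methyl ester and the C10 acetate is not allylic, so the lactone C3–O bond is the only allylic carboxylate. High dilution suppresses crossover between ion pairs, and any O-allylated enol ether can re-enter the cycle.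

Step 18
Reactants: 27 ten-membered ketone
Product: 29 (6R,8S,10R)-10-acetoxy-8,13-dihydroxy-1-oxogermacra-4(E),7(11)-dien-12,6-olide, via triol ester 28 (not isolated)
Conditions: HF·pyridine, pyridine, THF, 0 → 25 °C
Reagents that add atoms: none
Why: Acidic fluoride removes all three silyl groups; the C6 hydroxyl, held cis to the ester across C7=C11, lactonizes spontaneously (5-exo-trig acyl substitution), whereas the C8 hydroxyl is trans to it. Acidic rather than basic fluoride avoids acetyl migration from C10 to C8 and deprotonation at C6.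

Step 19
Reactants: 29 lactone diol
Product: 30 13-acetate (C8–OH free)
Conditions: AcCl (1.05 equiv), 2,4,6-collidine, CH2Cl2, −78 °C
Reagents that add atoms: acetyl chloride, CC(=O)Cl
Why: Selective acylation of the primary allylic alcohol over the hindered secondary C8 hydroxyl with acetyl chloride and collidine at low temperature.

Step 20
Reactants: 30 13-acetate
Product: 31 8-tiglate (4,5-alkene butenolide)
Conditions: (E)-MeCH=C(Me)COCl, DMAP, pyridine, CH2Cl2, 0 → 25 °C
Reagents that add atoms: tigloyl chloride, C/C=C(\C)C(=O)Cl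
Why: DMAP-catalysed esterification with the acid chloride; the tiglate is the stable (E) isomer, and only mild amine bases are used because H6 is γ to the lactone carbonyl.

Step 21
Reactants: 31 8-tiglate
Product: 32 target, (4R,5R,6S,8S,10R)-10,13-diacetoxy-4,5-epoxy-1-oxo-8-[(E)-2-methylbut-2-enoyloxy]germacr-7(11)-en-12,6-olide
Conditions: mCPBA, NaHCO3, CH2Cl2, 0 °C
Reagents that add atoms: 3-chloroperoxybenzoic acid, OOC(=O)c1cccc(Cl)c1
Why: Prilezhaev epoxidation; only C4=C5 is electron-rich, the butenolide and tiglate alkenes being deactivated. In a 6,12-olide the (E)-alkene stands roughly perpendicular to the ring with one face shielded, so the peracid should attack the outer face and give the parthenolide-type 4R,5R epoxide; the syn addition keeps the trans relationship of C3 and C6.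

## Compound list

1 | 2,2-dimethoxyacetaldehyde | COC(OC)C=O | starting material
2 | ethyl 2-(triphenylphosphoranylidene)propanoate | CCOC(=O)C(C)=P(c1ccccc1)(c1ccccc1)c1ccccc1 | starting material
3 | ethyl (2E)-4,4-dimethoxy-2-methylbut-2-enoate | CCOC(=O)/C(C)=C/C(OC)OC | intermediate
4 | (2E)-4,4-dimethoxy-2-methylbut-2-en-1-ol | OC/C(C)=C/C(OC)OC | intermediate
5 | 1-({[(2E)-4,4-dimethoxy-2-methylbut-2-en-1-yl]oxy}methyl)-4-methoxybenzene | COc1ccc(COC/C(C)=C/C(OC)OC)cc1 | intermediate
6 | (2E)-4-[(4-methoxybenzyl)oxy]-3-methylbut-2-enal | COc1ccc(COC/C(C)=C/C=O)cc1 | intermediate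
7 | methyl propiolate | C#CC(=O)OC | starting material
8 | methyl (4R,5E)-4-hydroxy-7-[(4-methoxybenzyl)oxy]-6-methylhept-5-en-2-ynoate | COC(=O)C#C[C@H](O)/C=C(\C)COCc1ccc(OC)cc1 | intermediate
9 | methyl (4R,5E)-4-[(tert-butyldimethylsilyl)oxy]-7-[(4-methoxybenzyl)oxy]-6-methylhept-5-en-2-ynoate | COC(=O)C#C[C@H](O[Si](C)(C)C(C)(C)C)/C=C(\C)COCc1ccc(OC)cc1 | intermediate
10 | alkenylcopper from syn stannylcupration of 9 (Cu on C11 cis to Me3Sn on C7) | COC(=O)/C([Cu])=C(/[Sn](C)(C)C)[C@H](O[Si](C)(C)C(C)(C)C)/C=C(\C)COCc1ccc(OC)cc1 | intermediate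
11 | methyl (2E,4R,5E)-4-[(tert-butyldimethylsilyl)oxy]-7-[(4-methoxybenzyl)oxy]-6-methyl-2-{[(triisopropylsilyl)oxy]methyl}-3-(trimethylstannyl)hepta-2,5-dienoate | COC(=O)/C(CO[Si](C(C)C)(C(C)C)C(C)C)=C(/[Sn](C)(C)C)[C@H](O[Si](C)(C)C(C)(C)C)/C=C(\C)COCc1ccc(OC)cc1 | intermediate
12 | (R)-citramalic acid | C[C@@](O)(CC(=O)O)C(=O)O | starting material
13 | 2-[(4R)-2,2,4-trimethyl-5-oxo-1,3-dioxolan-4-yl]acetic acid | C[C@]1(CC(=O)O)OC(C)(C)OC1=O | intermediate
14 | 2-[(4R)-2,2,4-trimethyl-5-oxo-1,3-dioxolan-4-yl]acetyl chloride | C[C@]1(CC(=O)Cl)OC(C)(C)OC1=O | intermediate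
15 | methyl (2E,4R,5E)-4-[(tert-butyldimethylsilyl)oxy]-7-[(4-methoxybenzyl)oxy]-6-methyl-2-{[(triisopropylsilyl)oxy]methyl}-3-{2-[(4R)-2,2,4-trimethyl-5-oxo-1,3-dioxolan-4-yl]acetyl}hepta-2,5-dienoate | COC(=O)/C(CO[Si](C(C)C)(C(C)C)C(C)C)=C(/C(=O)C[C@@]1(C)OC(C)(C)OC1=O)[C@H](O[Si](C)(C)C(C)(C)C)/C=C(\C)COCc1ccc(OC)cc1 | intermediate
16 | (8S) alcohol from reduction of 15 (2Z; other groups as 15) | COC(=O)/C(CO[Si](C(C)C)(C(C)C)C(C)C)=C(/[C@@H](O)C[C@@]1(C)OC(C)(C)OC1=O)[C@H](O[Si](C)(C)C(C)(C)C)/C=C(\C)COCc1ccc(OC)cc1 | intermediate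
17 | methyl (2Z,4R,5E)-4-[(tert-butyldimethylsilyl)oxy]-3-{(1S)-1-[(tert-butyldimethylsilyl)oxy]-2-[(4R)-2,2,4-trimethyl-5-oxo-1,3-dioxolan-4-yl]ethyl}-7-[(4-methoxybenzyl)oxy]-6-methyl-2-{[(triisopropylsilyl)oxy]methyl}hepta-2,5-dienoate | COC(=O)/C(CO[Si](C(C)C)(C(C)C)C(C)C)=C(/[C@@H](O[Si](C)(C)C(C)(C)C)C[C@@]1(C)OC(C)(C)OC1=O)[C@H](O[Si](C)(C)C(C)(C)C)/C=C(\C)COCc1ccc(OC)cc1 | intermediate
18 | seco hydroxy acid (C1 CO2H, 10R tertiary OH, 8S and 6R TBS ethers, C13 TIPS ether, C12 methyl ester cis to C6, C3 PMB ether, 4E) | COC(=O)/C(CO[Si](C(C)C)(C(C)C)C(C)C)=C(/[C@@H](O[Si](C)(C)C(C)(C)C)C[C@@](C)(O)C(=O)O)[C@H](O[Si](C)(C)C(C)(C)C)/C=C(\C)COCc1ccc(OC)cc1 | intermediate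
19 | mixed acetic anhydride of the C10 acetate | COC(=O)/C(CO[Si](C(C)C)(C(C)C)C(C)C)=C(/[C@@H](O[Si](C)(C)C(C)(C)C)C[C@@](C)(OC(C)=O)C(=O)OC(C)=O)[C@H](O[Si](C)(C)C(C)(C)C)/C=C(\C)COCc1ccc(OC)cc1 | intermediate
20 | seco acetoxy acid (as 18 with 10R acetate) | COC(=O)/C(CO[Si](C(C)C)(C(C)C)C(C)C)=C(/[C@@H](O[Si](C)(C)C(C)(C)C)C[C@@](C)(OC(C)=O)C(=O)O)[C@H](O[Si](C)(C)C(C)(C)C)/C=C(\C)COCc1ccc(OC)cc1 | intermediate
21 | Meldrum's acid (2,2-dimethyl-1,3-dioxane-4,6-dione) | CC1(C)OC(=O)CC(=O)O1 | starting material
22 | C1 acid chloride of 20 | COC(=O)/C(CO[Si](C(C)C)(C(C)C)C(C)C)=C(/[C@@H](O[Si](C)(C)C(C)(C)C)C[C@@](C)(OC(C)=O)C(Cl)=O)[C@H](O[Si](C)(C)C(C)(C)C)/C=C(\C)COCc1ccc(OC)cc1 | intermediate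
23 | acyl Meldrum's acid (enol form), C3 PMB ether | COC(=O)/C(CO[Si](C(C)C)(C(C)C)C(C)C)=C(/[C@@H](O[Si](C)(C)C(C)(C)C)C[C@@](C)(OC(C)=O)C(O)=C1C(=O)OC(C)(C)OC1=O)[C@H](O[Si](C)(C)C(C)(C)C)/C=C(\C)COCc1ccc(OC)cc1 | intermediate
24 | acyl Meldrum's acid with free C3–OH | COC(=O)/C(CO[Si](C(C)C)(C(C)C)C(C)C)=C(/[C@@H](O[Si](C)(C)C(C)(C)C)C[C@@](C)(OC(C)=O)C(O)=C1C(=O)OC(C)(C)OC1=O)[C@H](O[Si](C)(C)C(C)(C)C)/C=C(\C)CO | intermediate
25 | acylketene (C1 ketone, C2=C=O) with free C3–OH | COC(=O)/C(CO[Si](C(C)C)(C(C)C)C(C)C)=C(/[C@@H](O[Si](C)(C)C(C)(C)C)C[C@@](C)(OC(C)=O)C(=O)C=C=O)[C@H](O[Si](C)(C)C(C)(C)C)/C=C(\C)CO | intermediate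
26 | twelve-membered allyl β-keto lactone | CC(C)(C)[Si](C)(C)O[C@H]1C[C@@](C)(OC(C)=O)C(=O)CC(=O)OC/C(C)=C/[C@@H](O[Si](C)(C)C(C)(C)C)/C1=C(/CO[Si](C(C)C)(C(C)C)C(C)C)C(=O)OC | intermediate
27 | ten-membered 1-keto (E)-4-ene | CC(C)(C)[Si](C)(C)O[C@H]1C[C@@](C)(OC(C)=O)C(=O)CC/C(C)=C/[C@@H](O[Si](C)(C)C(C)(C)C)/C1=C(/CO[Si](C(C)C)(C(C)C)C(C)C)C(=O)OC | intermediate
28 | ten-membered triol methyl ester (6-OH, 8-OH, 13-OH) | O[C@H]1C[C@@](C)(OC(C)=O)C(=O)CC/C(C)=C/[C@@H](O)/C1=C(/CO)C(=O)OC | intermediate
29 | (6R,8S,10R)-10-acetoxy-8,13-dihydroxy-1-oxogermacra-4(E),7(11)-dien-12,6-olide | O[C@H]1C[C@@](C)(OC(C)=O)C(=O)CC/C(C)=C/[C@H]2OC(=O)C(CO)=C12 | intermediate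
30 | (6R,8S,10R)-10,13-diacetoxy-8-hydroxy-1-oxogermacra-4(E),7(11)-dien-12,6-olide | O[C@H]1C[C@@](C)(OC(C)=O)C(=O)CC/C(C)=C/[C@H]2OC(=O)C(COC(C)=O)=C12 | intermediate
31 | (6R,8S,10R)-10,13-diacetoxy-1-oxo-8-tigloyloxygermacra-4(E),7(11)-dien-12,6-olide | C/C=C(\C)C(=O)O[C@H]1C[C@@](C)(OC(C)=O)C(=O)CC/C(C)=C/[C@H]2OC(=O)C(COC(C)=O)=C12 | intermediate
32 | (4R,5R,6S,8S,10R)-10,13-diacetoxy-4,5-epoxy-1-oxo-8-tigloyloxygermacr-7(11)-en-12,6-olide | C/C=C(\C)C(=O)O[C@H]1C[C@@](C)(OC(C)=O)C(=O)CC[C@@]2(C)O[C@@H]2[C@H]2OC(=O)C(COC(C)=O)=C12 | target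

## Step count and least certain steps

Total: 21 steps. Longest linear sequence: 19 steps (steps 1–7 and 10–21); steps 8 and 9 make the citramalate fragment.

**Step 17 (key step).** The syn allylpalladium unit may isomerize to the anti form before C–C bond formation and close to the (Z)-cycloalkene, which is the less strained ring. Proton transfer to the enolate may give the uncyclized methyl ketone with loss of the allyl unit as a diene. Crossover between ion pairs would give oligomers. The fallback forms the same C2–C3 bond by an allylic alkylation with a stabilized nucleophile. It sets out from 23 and returns at 29.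
- Heating 23 with 2-(trimethylsilyl)ethanol in toluene traps the acylketene intermolecularly as the 2-(trimethylsilyl)ethyl β-keto ester F1.
- DDQ frees the allylic alcohol F2, and methyl chloroformate/pyridine gives the allylic methyl carbonate F3.
- Pd(PPh3)4 at high dilution under neutral conditions effects intramolecular allylic alkylation (Trost-type macrocyclization) to the ten-membered β-keto ester F4.
- Bu4NF buffered with acetic acid, then mild acid, removes the silylethyl ester with decarboxylation and all silyl ethers; lactonization gives 29.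

**Step 7.** The α-cuprio ester may equilibrate through its allenoate before alkylation, giving the geometric isomer with the ester cis to tin, and the chloro ether may react at oxygen instead of carbon. The fallback builds the alkene by stereospecific palladium chemistry only. It sets out from 9 (with 14) and returns at 17.
- Pd(PPh3)4-catalysed syn addition of Me6Sn2 to 9 gives the (Z)-2,3-bis(trimethylstannyl) ester F5.
- Stille acylation with 14 at the more reactive β-stannyl group gives the α-stannyl keto ester F6.
- Iodine gives the α-iodo enone F7.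
- CBS reduction and silylation as in step 11 give the α-iodo silyl ether F8.
- Stille coupling with Bu3SnCH2OH gives the C13 alcohol F9, and TIPSOTf gives 17.

**Step 10.** Transmetalation at the fully substituted alkenyl tin centre may be too slow, so that protodestannylation or decarbonylation of the acylpalladium species takes over. The fallback replaces acylation by addition to an aldehyde. It sets out from 11 and 14 and returns at 15.
- Iodine converts 11 into the alkenyl iodide F10.
- LiAlH(OtBu)3 at −78 °C reduces 14 to the aldehyde F11.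
- CrCl2 with catalytic NiCl2 (Nozaki–Hiyama–Kishi coupling) gives the allylic alcohols F12 as a C8 epimer mixture.
- Dess–Martin periodinane gives 15.

**Step 21.** Facial selectivity may be poor if the ten-membered ring, which lacks the usual second endocyclic alkene of a germacrolide, populates conformers that expose both faces of C4=C5. The fallback replaces substrate control by reagent control: epoxidation of 31 with the fructose-derived Shi ketone (enantiomer chosen for the 4R,5R face) and KHSO5, which gives 32 directly and needs no new compound.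

## Further compounds

F1 | step 17 | 2-(trimethylsilyl)ethyl β-keto ester of the seco chain, C3 PMB ether | COC(=O)/C(CO[Si](C(C)C)(C(C)C)C(C)C)=C(/[C@@H](O[Si](C)(C)C(C)(C)C)C[C@@](C)(OC(C)=O)C(=O)CC(=O)OCC[Si](C)(C)C)[C@H](O[Si](C)(C)C(C)(C)C)/C=C(\C)COCc1ccc(OC)cc1
F2 | step 17 | the same β-keto ester with free C3–OH | COC(=O)/C(CO[Si](C(C)C)(C(C)C)C(C)C)=C(/[C@@H](O[Si](C)(C)C(C)(C)C)C[C@@](C)(OC(C)=O)C(=O)CC(=O)OCC[Si](C)(C)C)[C@H](O[Si](C)(C)C(C)(C)C)/C=C(\C)CO
F3 | step 17 | C3 allylic methyl carbonate of F2 | COC(=O)/C(CO[Si](C(C)C)(C(C)C)C(C)C)=C(/[C@@H](O[Si](C)(C)C(C)(C)C)C[C@@](C)(OC(C)=O)C(=O)CC(=O)OCC[Si](C)(C)C)[C@H](O[Si](C)(C)C(C)(C)C)/C=C(\C)COC(=O)OC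
F4 | step 17 | ten-membered β-keto ester (2-(trimethylsilyl)ethyl ester on C2, C2 epimers) | CC(C)(C)[Si](C)(C)O[C@H]1C[C@@](C)(OC(C)=O)C(=O)C(C(=O)OCC[Si](C)(C)C)C/C(C)=C/[C@@H](O[Si](C)(C)C(C)(C)C)/C1=C(/CO[Si](C(C)C)(C(C)C)C(C)C)C(=O)OC
F5 | step 7 | methyl (2Z,4R,5E)-4-[(tert-butyldimethylsilyl)oxy]-7-[(4-methoxybenzyl)oxy]-6-methyl-2,3-bis(trimethylstannyl)hepta-2,5-dienoate | COC(=O)/C([Sn](C)(C)C)=C(/[Sn](C)(C)C)[C@H](O[Si](C)(C)C(C)(C)C)/C=C(\C)COCc1ccc(OC)cc1
F6 | step 7 | α-trimethylstannyl keto ester (C7 acylated by 14) | COC(=O)/C([Sn](C)(C)C)=C(/C(=O)C[C@@]1(C)OC(C)(C)OC1=O)[C@H](O[Si](C)(C)C(C)(C)C)/C=C(\C)COCc1ccc(OC)cc1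
F7 | step 7 | α-iodo keto ester | COC(=O)/C(I)=C(/C(=O)C[C@@]1(C)OC(C)(C)OC1=O)[C@H](O[Si](C)(C)C(C)(C)C)/C=C(\C)COCc1ccc(OC)cc1
F8 | step 7 | α-iodo ester with (8S) TBS ether | COC(=O)/C(I)=C(/[C@@H](O[Si](C)(C)C(C)(C)C)C[C@@]1(C)OC(C)(C)OC1=O)[C@H](O[Si](C)(C)C(C)(C)C)/C=C(\C)COCc1ccc(OC)cc1
F9 | step 7 | C13 primary alcohol (17 without the TIPS group) | COC(=O)/C(CO)=C(/[C@@H](O[Si](C)(C)C(C)(C)C)C[C@@]1(C)OC(C)(C)OC1=O)[C@H](O[Si](C)(C)C(C)(C)C)/C=C(\C)COCc1ccc(OC)cc1
F10 | step 10 | alkenyl iodide from 11 (iodine at C7) | COC(=O)/C(CO[Si](C(C)C)(C(C)C)C(C)C)=C(/I)[C@H](O[Si](C)(C)C(C)(C)C)/C=C(\C)COCc1ccc(OC)cc1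
F11 | step 10 | 2-[(4R)-2,2,4-trimethyl-5-oxo-1,3-dioxolan-4-yl]acetaldehyde | C[C@]1(CC=O)OC(C)(C)OC1=O
F12 | step 10 | C8 allylic alcohols (both C8 epimers) | COC(=O)/C(CO[Si](C(C)C)(C(C)C)C(C)C)=C(/C(O)C[C@@]1(C)OC(C)(C)OC1=O)[C@H](O[Si](C)(C)C(C)(C)C)/C=C(\C)COCc1ccc(OC)cc1
F0 | step 21 | none | none
A1 | alternative 1 | 4,5-alkene butenolide lacking the epoxide (identical with 31) | C/C=C(\C)C(=O)O[C@H]1C[C@@](C)(OC(C)=O)C(=O)CC/C(C)=C/[C@H]2OC(=O)C(COC(C)=O)=C12
A2 | alternative 1 | ten-membered 4,7(11)-dienoic acid with C6 methylene | C/C=C(\C)C(=O)O[C@H]1C[C@@](C)(OC(C)=O)C(=O)CC/C(C)=C/C/C1=C(/COC(C)=O)C(=O)O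
A3 | alternative 2 | ten-membered 1,6-diketone with C8 ketal and (Z)-C3=C4 alkene | C[C@@H]1CC2(OCCO2)CC(=O)C/C(C)=C\CC1=O
A4 | alternative 2 | bicyclic hexahydronaphthalene ethylene ketal with tetrasubstituted C1=C6 and trisubstituted C3=C4 | C[C@@H]1CC2(OCCO2)CC2=C1CC=C(C)C2
A5 | alternative 3 | 8-hydroxy macrocycle lacking the tiglate | O[C@H]1C[C@@](C)(OC(C)=O)C(=O)CC[C@@]2(C)O[C@@H]2[C@H]2OC(=O)C(COC(C)=O)=C12
A6 | alternative 3 | seco C7-bromobutenolide C8 aldehyde | O=CC[C@@](C)(OC(C)=O)C(=O)CC[C@@]1(C)O[C@@H]1[C@H]1OC(=O)C(COC(C)=O)=C1Br
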